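**Remark on the chemistry.** Compounds 20 and 21 each carry one stereocentre (C3 of the lactone, then the carbinol carbon) and are carried as racemates. That carbon becomes a ketone in step 13 and sp2 in the target, so no stereocontrol is attempted.

## Analysis of the target

The target is an isocoumarin (1H-isochromen-1-one): a benzo ring (ring A) fused to a six-membered enol lactone, with a pentyl chain on C3, a free hydroxyl on C6 and an aryloxy group on C8. The aryl group (ring B) is 2-hydroxy-4-methoxy-6-pentylphenyl, joined to C8 through a diaryl ether oxygen on C1', so the ether carbon of ring B is flanked by a hydroxyl and a pentyl chain and that of ring A by the lactone carbonyl carbon C8a. There is no stereocentre and no stereogenic double bond, so any stereocentre made on the way has to be erased. The sensitive points are the enol lactone (opened by base and nucleophiles), the two free phenols that must be told apart from the one methyl ether, the electron-rich ring B, and several benzylic C–H positions (the pentyl CH2 on ring B, and C4 in any dihydro intermediate). The difficulty lies in the crowded, tri-ortho-substituted diaryl ether and in the 1,2,3,5-substitution of ring A, where the carbonyl carbon must sit exactly between the aryloxy carbon C8 and the ring-fusion carbon C4a. The plan rests on the four-atom unit C1–C8a–C4a–C4. C1 and C4 hang on adjacent benzo carbons and the aryloxy group sits beside C8a, which is the connectivity of a benzocyclobutenone (C1 the ketone carbon, C4 the CH2) obtainable from a 3-aryloxyaryne and a ketene acetal. The two remaining ring atoms, O2 and C3 with its pentyl chain, are the carbonyl group of a six-carbon aldehyde.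

## Retrosynthetic reasoning

Target 24 is traced back first to its dibenzyl ether 23. Benzyl is the protecting group for both phenols because it can be removed by a Lewis acid at low temperature without touching the methyl ether or reducing the C3=C4 bond, and because it survives every earlier step.

The enol lactone of 23 is cut at the C1–O2 bond and C3 is taken to the ketone level, giving keto amide 22. An ortho-(2-oxoalkyl)benzamide closes to an isocoumarin under acid. Compound 22 comes from hydroxy amide 21 by alcohol oxidation, and 21 from the racemic isochroman-1-one 20 by opening the lactone with a secondary amine. This three-step detour replaces a direct dehydrogenation of 20. A radical bromination–elimination or a quinone oxidation at C4 would have to compete with the pentyl CH2 on the electron-rich ring B and with the two benzylic ether CH2 groups, all better hydrogen donors than C4–H, which is benzylic to the electron-poorer ring and lies next to the oxygen-bearing C3. Moving the oxidation to the carbinol carbon avoids that competition.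

The key disconnection cuts 20 at C3–C4 and C1–O2. This leaves hexanal 18 and the o-quinoid vinylketene 19, which is the ring-opened valence isomer of benzocyclobutenone 17. The cut is made here because it removes both non-benzo atoms of the lactone ring in one step, uses a cheap aldehyde that brings the whole C3 side chain, and leaves a precursor whose substitution pattern is fixed by aryne chemistry. The forward reaction has to open the four-membered ring thermally and capture the ketene with an aldehyde C=O in the right orientation.

Ketone 17 comes from its diethyl ketal 16, and 16 from the formal [2+2] of aryne 15 with ketene acetal 14. The two bonds of the four-membered ring to ring A are cut. The aryloxy group next to the triple bond polarises the aryne so that the ketal carbon ends up beside it, which is the regiochemistry the lactone carbonyl needs.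

Aryne 15 is generated from bromide 13, whose only hydrogen ortho to bromine lies on the side away from the aryloxy group, so only one aryne can form. Bromide 13 is traced through diazonium salt 12 and aniline 11 to nitro diaryl ether 10. The nitro group serves twice: it activates the ortho fluorine of 9 for the SNAr reaction with phenol 7 that makes the hindered ether bond, and it is then converted into the bromine. The ether is cut on the ring A side because ring B is far too electron-rich to be an SNAr electrophile. Fluoronitroarene 9 is the benzyl ether of commercial phenol 8.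

Phenol 7 is traced to aldehyde 5 by a Baeyer–Villiger disconnection through formate 6, and 5 to olivetol 1 by benzylation (from 4), selective methylation (from 3) and formylation through iminium salt 2. Olivetol already has the 1,3,5-pattern of two oxygens and the pentyl chain. The formyl group marks the carbon that will carry the ether oxygen and also differentiates the two hydroxyls, because the one ortho to it is hydrogen-bonded and reacts second.

## Alternatives that were turned down

Alternative 1: Here the benzo ring itself is disconnected at C4a–C8a, C5–C6 and C7–C8. In the forward sense a rhodium-catalysed [2+2+2] cyclotrimerisation joins the enol-ester-tethered diyne A2 with the ethynylboronate A3 to give boronate A1, closing ring A and the lactone ring together. Oxidation of the C–B bond and removal of one benzyl group would finish the synthesis.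
- For: it is the most convergent plan, the C3=C4 bond is present from the start as the enol ester, and only one protecting group is needed. On convergence and on oxidation level it is stronger than the chosen route.
- Against: A2 is the ester of an aryloxypropiolic acid (an alkynyl ether of a di-ortho-substituted phenol) with a geometrically defined Z enynol. Both halves are hard to make and the assembled ester is labile towards nucleophiles and towards metal insertion into the acyl–oxygen bond. The cyclotrimerisation must also place boron on C6 and not on C7, which rests only on a steric preference, and homotrimerisation of A3 competes.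
- Comparison: the risk sits in the fragment synthesis as well as in the key step. The chosen route offers fragments made by standard reactions and a single uncertain step that can be bypassed without redesign.

Alternative 2: Ring A is disconnected at C8–C8a and C4a–C5 as an Alder–Rickert synthesis. The 1-aryloxy-3-silyloxycyclohexadiene A5 adds to ynoate A6, the bicyclo[2.2.2]octadiene loses its saturated two-carbon bridge by cycloreversion, and desilylation gives resorcylate A4. Acid would then unmask the ketone and close the enol lactone, and debenzylation would follow.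
- For: the polarisation of A5 fixes the regiochemistry (its unsubstituted terminus bonds to the ynoate β-carbon, its aryloxy-bearing terminus to the ester-bearing carbon). The C6 hydroxyl arrives free and distinct, and C3 is already at the ketone level, so no oxidation-state correction is needed at the end. On that point it is stronger than the chosen route, which spends three steps on it.
- Against: A6 is a β-alkyl ynoate with a single activating group. The new bond to the ester-bearing carbon must form at a diene terminus that carries the bulky di-ortho-substituted aryloxy group. The cycloaddition–cycloreversion therefore needs prolonged high temperature, at which a silyl dienol ether such as A5 is prone to isomerise or lose silicon. A5 also has to be made from phenol 7 by vinylogous ester formation and kinetic enolisation.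
- Comparison: the step count is similar. The chosen route forms only two bonds onto an aromatic ring that is already assembled, and the aryne step that builds its precursor follows a well-established regiochemical rule.

Alternative 3: Ring B is disconnected at C1'–C6' and C2'–C3'. The anion of aryloxymalonate A8 adds to enone A9 and the methyl ketone enolate then closes onto one ester, giving cyclohexanedione A7, in which ring A is a toluamide set up for later lateral metalation.
- For: the diaryl ether coupling is avoided altogether, since the C–O bond comes from simple alkylation of a ring A phenol with a halomalonate. On that point it is stronger than the chosen route, which relies on an SNAr reaction of a hindered phenoxide. The toluamide also leads to the isocoumarin by established chemistry.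
- Against: it builds an aromatic ring that olivetol 1 already supplies with the correct pattern. The Michael addition must create a quaternary, oxygen-bearing carbon on a β-alkyl enone and is slow and reversible. After A7 the ester has to be removed, the dione dehydrogenated to a resorcinol while the α-aryloxy group is kept, the 4'-hydroxyl methylated in the presence of the 2'-hydroxyl, and the isocoumarin still built by lateral metalation, acylation and cyclisation.
- Comparison: this is at least six further steps with two selectivity problems. The chosen route takes ring B intact from olivetol 1 and is shorter.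

Key step: step 11

## Route

Step 1
Reactants: 1 olivetol (5-pentylbenzene-1,3-diol)
Product: 3 2,4-dihydroxy-6-pentylbenzaldehyde, via iminium chloride 2 (not isolated)
Conditions: POCl3, DMF, 0 → 25 °C; then H2O, 50 °C
Reagents that add atoms: N,N-dimethylformamide, CN(C)C=O; water, O
Why: Vilsmeier–Haack formylation; the chloroiminium ion attacks para to one hydroxyl and ortho to the other, the carbon next to the pentyl chain being preferred over the doubly flanked carbon between the hydroxyls as with other 5-alkylresorcinols, and water hydrolyses iminium salt 2 to the aldehyde.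

Step 2
Reactants: 3 2,4-dihydroxy-6-pentylbenzaldehyde
Product: 4 2-hydroxy-4-methoxy-6-pentylbenzaldehyde
Conditions: MeI (1.05 equiv), K2CO3, acetone, 25 °C
Reagents that add atoms: iodomethane, CI
Why: Williamson methylation under weak base; the 4-hydroxyl is the more acidic and free phenol while the 2-hydroxyl is held in a hydrogen bond to the formyl group, so one equivalent of MeI alkylates O4 selectively.

Step 3
Reactants: 4 2-hydroxy-4-methoxy-6-pentylbenzaldehyde
Product: 5 2-(benzyloxy)-4-methoxy-6-pentylbenzaldehyde
Conditions: BnBr, K2CO3, DMF, 60 °C
Reagents that add atoms: benzyl bromide, BrCc1ccccc1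
Why: Williamson benzylation of the remaining chelated phenol at higher temperature; benzyl survives the amide base, acid and heat of the later steps and is removed at the end without touching the methyl ether.

Step 4
Reactants: 5 2-(benzyloxy)-4-methoxy-6-pentylbenzaldehyde
Product: 7 2-(benzyloxy)-4-methoxy-6-pentylphenol, via aryl formate 6 (not isolated)
Conditions: mCPBA, CH2Cl2, 0 → 25 °C; then K2CO3 (cat.), MeOH, 25 °C
Reagents that add atoms: 3-chloroperoxybenzoic acid, OOC(=O)c1cccc(Cl)c1
Why: Baeyer–Villiger (Dakin-type) oxidation; the electron-rich aryl group migrates in preference to hydride to give formate 6, and mild methanolysis frees the phenol, so the oxygen lands on the carbon flanked by benzyloxy and pentyl.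

Step 5
Reactants: 8 3-fluoro-4-nitrophenol
Product: 9 4-(benzyloxy)-2-fluoro-1-nitrobenzene
Conditions: BnBr, K2CO3, acetone, 50 °C
Reagents that add atoms: benzyl bromide, BrCc1ccccc1
Why: Williamson benzylation; the nitrophenoxide is too weak a nucleophile to displace the fluoride of a second molecule at this temperature, so O-alkylation dominates.

Step 6
Reactants: 7 2-(benzyloxy)-4-methoxy-6-pentylphenol; 9 4-(benzyloxy)-2-fluoro-1-nitrobenzene
Product: 10 4-(benzyloxy)-2-[2-(benzyloxy)-4-methoxy-6-pentylphenoxy]-1-nitrobenzene
Conditions: K2CO3, DMF, 80 °C, under N2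
Reagents that add atoms: none
Why: SNAr by addition–elimination; the fluoride ortho to the nitro group is the only activated site and is displaced by the hindered phenoxide of 7 through a Meisenheimer adduct, which tolerates the two ortho substituents of the nucleophile better than a metal-catalysed coupling would.

Step 7
Reactants: 10 4-(benzyloxy)-2-[2-(benzyloxy)-4-methoxy-6-pentylphenoxy]-1-nitrobenzene
Product: 11 4-(benzyloxy)-2-[2-(benzyloxy)-4-methoxy-6-pentylphenoxy]aniline
Conditions: Fe, NH4Cl, EtOH/H2O, 80 °C
Reagents that add atoms: none
Why: Béchamp-type dissolving-metal reduction of the nitro group under near-neutral conditions, which leaves the benzyl ethers and the diaryl ether untouched because no hydrogenolysis catalyst is present.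

Step 8
Reactants: 11 4-(benzyloxy)-2-[2-(benzyloxy)-4-methoxy-6-pentylphenoxy]aniline
Product: 13 4-(benzyloxy)-1-bromo-2-[2-(benzyloxy)-4-methoxy-6-pentylphenoxy]benzene, via diazonium bromide 12 (not isolated)
Conditions: NaNO2, 48% aq. HBr, MeCN, 0 °C; then CuBr (0.3 equiv), 0 → 50 °C
Reagents that add atoms: hydrobromic acid, Br
Why: Sandmeyer bromination; diazotisation, then CuBr-mediated electron transfer, loss of dinitrogen and bromine transfer to the aryl radical. Pschorr-type closure onto ring B is blocked because both of its positions ortho to the ether oxygen are substituted.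

Step 9
Reactants: 13 4-(benzyloxy)-1-bromo-2-[2-(benzyloxy)-4-methoxy-6-pentylphenoxy]benzene; 14 1,1-diethoxyethene
Product: 16 3-(benzyloxy)-5-[2-(benzyloxy)-4-methoxy-6-pentylphenoxy]-7,7-diethoxybicyclo[4.2.0]octa-1,3,5-triene, via aryne 15 (not isolated)
Conditions: NaNH2 (4 equiv), 14 (3 equiv), THF, 65 °C
Reagents that add atoms: none
Why: Amide-base dehydrobromination removes the only hydrogen ortho to bromine and gives aryne 15, which undergoes the known stepwise [2+2] with a ketene acetal. The CH2 carbon of 14 attacks the aryne carbon remote from the aryloxy group, so the aryl anion forms beside that inductively stabilising oxygen and closes onto the oxocarbenium carbon. The ketal carbon therefore ends up next to the aryloxy-bearing carbon, as is known for 3-alkoxyarynes.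

Step 10
Reactants: 16 3-(benzyloxy)-5-[2-(benzyloxy)-4-methoxy-6-pentylphenoxy]-7,7-diethoxybicyclo[4.2.0]octa-1,3,5-triene
Product: 17 3-(benzyloxy)-5-[2-(benzyloxy)-4-methoxy-6-pentylphenoxy]bicyclo[4.2.0]octa-1,3,5-trien-7-one
Conditions: 1 M aq. HCl, THF, 25 °C
Reagents that add atoms: water, O
Why: Acid-catalysed ketal hydrolysis; aryl benzyl ethers and the diaryl ether are inert to dilute aqueous acid at room temperature.

Step 11
Reactants: 17 3-(benzyloxy)-5-[2-(benzyloxy)-4-methoxy-6-pentylphenoxy]bicyclo[4.2.0]octa-1,3,5-trien-7-one; 18 hexanal
Product: 20 racemic 6-(benzyloxy)-8-[2-(benzyloxy)-4-methoxy-6-pentylphenoxy]-3-pentylisochroman-1-one, via o-quinoid vinylketene 19 (not isolated)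
Conditions: 18 (10 equiv, freshly distilled), o-xylene, 4 Å MS, sealed tube, 160 °C
Reagents that add atoms: none
Why: On heating, the C7(=O)–C8H2 σ bond of 17 opens in a reversible 4π electrocyclic reaction to the o-quinoid vinylketene 19, in which the former CH2 is an exocyclic methylene on C4a and the former ketone carbon a ketene carbon on C8a. The C=O of 18 then adds across these termini as a heterodienophile, its oxygen bonding to the electrophilic ketene carbon (C1–O2) and its carbon to the methylene terminus (C3–C4), in one asynchronous step or through a short-lived zwitterion, and ring A rearomatises as the bonds form. The closest known reaction type is the oxa-[4+2] capture of benzocyclobutenone-derived vinylketenes by aldehydes and ketones to give isochroman-1-ones; an enolisable aliphatic aldehyde is the less explored partner, hence the large excess. The lactone ring closes by this intermolecular [4+2] mode, both ring bonds being made in the one operation. The new stereocentre C3 forms without any controlling element, so 20 is racemic, which is immaterial because that carbon becomes a ketone in step 13. The selectivity needed is orientational (oxygen to C1, carbon to C4) and is secured by the polarity of 19, whose ketene carbon is the only strongly electrophilic site and whose methylene is the nucleophilic end of a dienolate-like system. Reclosure to 17 is the main competing path but is non-destructive, and intramolecular acylation of ring B by the ketene is blocked because both ortho positions of that ring are substituted.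

Step 12
Reactants: 20 racemic 6-(benzyloxy)-8-[2-(benzyloxy)-4-methoxy-6-pentylphenoxy]-3-pentylisochroman-1-one
Product: 21 racemic 4-(benzyloxy)-2-[2-(benzyloxy)-4-methoxy-6-pentylphenoxy]-6-(2-hydroxyheptyl)-N,N-dimethylbenzamide
Conditions: AlMe3, Me2NH (2 M in THF), CH2Cl2, 0 → 40 °C; aq. work-up
Reagents that add atoms: dimethylamine, CNC
Why: Weinreb-type aminolysis of a lactone by the aluminium amide Me2AlNMe2 formed in the flask, a reagent strong enough for a hindered aryl lactone; the tertiary hydroxy amide does not relactonise under neutral conditions.

Step 13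
Reactants: 21 racemic 4-(benzyloxy)-2-[2-(benzyloxy)-4-methoxy-6-pentylphenoxy]-6-(2-hydroxyheptyl)-N,N-dimethylbenzamide
Product: 22 4-(benzyloxy)-2-[2-(benzyloxy)-4-methoxy-6-pentylphenoxy]-N,N-dimethyl-6-(2-oxoheptyl)benzamide
Conditions: Dess–Martin periodinane, CH2Cl2, 25 °C
Reagents that add atoms: none
Why: Dess–Martin oxidation of the secondary alcohol under neutral conditions; it removes the stereocentre and brings C3 to the oxidation level of the enol lactone without any benzylic C–H functionalisation.

Step 14
Reactants: 22 4-(benzyloxy)-2-[2-(benzyloxy)-4-methoxy-6-pentylphenoxy]-N,N-dimethyl-6-(2-oxoheptyl)benzamide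
Product: 23 6-(benzyloxy)-8-[2-(benzyloxy)-4-methoxy-6-pentylphenoxy]-3-pentyl-1H-isochromen-1-one
Conditions: AcOH, 110 °C
Reagents that add atoms: none
Why: Acid-catalysed cyclodehydration of an ortho-(2-oxoalkyl)benzamide, the usual last stage of toluamide-based isocoumarin syntheses; closure between the ketone (as its enol) and the amide carbonyl with loss of dimethylamine gives the conjugated enol lactone. A tertiary amide is used so that no isoquinolone can form, and aryl benzyl ethers are stable in hot acetic acid.

Step 15
Reactants: 23 6-(benzyloxy)-8-[2-(benzyloxy)-4-methoxy-6-pentylphenoxy]-3-pentyl-1H-isochromen-1-one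
Product: 24 6-hydroxy-8-(2-hydroxy-4-methoxy-6-pentylphenoxy)-3-pentyl-1H-isochromen-1-one (target)
Conditions: BCl3 (1 M in CH2Cl2), C6HMe5, CH2Cl2, −78 °C; then MeOH
Reagents that add atoms: none
Why: Lewis-acid debenzylation of aryl benzyl ethers with BCl3 and pentamethylbenzene as a non-basic cation scavenger; at low temperature the aryl methyl ether, the diaryl ether and the enol lactone are not cleaved, and the C3=C4 bond is not exposed to hydrogenation.

## Compound list

1 | olivetol (5-pentylbenzene-1,3-diol) | CCCCCc1cc(O)cc(O)c1 | starting material
2 | N-[(2,4-dihydroxy-6-pentylphenyl)methylidene]-N-methylmethanaminium chloride | CCCCCc1cc(O)cc(O)c1C=[N+](C)C.[Cl-] | intermediate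
3 | 2,4-dihydroxy-6-pentylbenzaldehyde | CCCCCc1cc(O)cc(O)c1C=O | intermediate
4 | 2-hydroxy-4-methoxy-6-pentylbenzaldehyde | CCCCCc1cc(OC)cc(O)c1C=O | intermediate
5 | 2-(benzyloxy)-4-methoxy-6-pentylbenzaldehyde | CCCCCc1cc(OC)cc(OCc2ccccc2)c1C=O | intermediate
6 | 2-(benzyloxy)-4-methoxy-6-pentylphenyl formate | CCCCCc1cc(OC)cc(OCc2ccccc2)c1OC=O | intermediate
7 | 2-(benzyloxy)-4-methoxy-6-pentylphenol | CCCCCc1cc(OC)cc(OCc2ccccc2)c1O | intermediate
8 | 3-fluoro-4-nitrophenol | Oc1ccc([N+](=O)[O-])c(F)c1 | starting material
9 | 4-(benzyloxy)-2-fluoro-1-nitrobenzene | [O-][N+](=O)c1ccc(OCc2ccccc2)cc1F | intermediate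
10 | 4-(benzyloxy)-2-[2-(benzyloxy)-4-methoxy-6-pentylphenoxy]-1-nitrobenzene | CCCCCc1cc(OC)cc(OCc2ccccc2)c1Oc1cc(OCc2ccccc2)ccc1[N+](=O)[O-] | intermediate
11 | 4-(benzyloxy)-2-[2-(benzyloxy)-4-methoxy-6-pentylphenoxy]aniline | CCCCCc1cc(OC)cc(OCc2ccccc2)c1Oc1cc(OCc2ccccc2)ccc1N | intermediate
12 | 4-(benzyloxy)-2-[2-(benzyloxy)-4-methoxy-6-pentylphenoxy]benzenediazonium bromide | CCCCCc1cc(OC)cc(OCc2ccccc2)c1Oc1cc(OCc2ccccc2)ccc1[N+]#N.[Br-] | intermediate
13 | 4-(benzyloxy)-1-bromo-2-[2-(benzyloxy)-4-methoxy-6-pentylphenoxy]benzene | CCCCCc1cc(OC)cc(OCc2ccccc2)c1Oc1cc(OCc2ccccc2)ccc1Br | intermediate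
14 | 1,1-diethoxyethene | C=C(OCC)OCC | starting material
15 | 5-(benzyloxy)-3-[2-(benzyloxy)-4-methoxy-6-pentylphenoxy]-1,2-didehydrobenzene (aryne) | CCCCCc1cc(OC)cc(OCc2ccccc2)c1OC1=CC(OCc2ccccc2)=CC#C1 | intermediate
16 | 3-(benzyloxy)-5-[2-(benzyloxy)-4-methoxy-6-pentylphenoxy]-7,7-diethoxybicyclo[4.2.0]octa-1,3,5-triene | CCCCCc1cc(OC)cc(OCc2ccccc2)c1Oc1cc(OCc2ccccc2)cc2c1C(OCC)(OCC)C2 | intermediate
17 | 3-(benzyloxy)-5-[2-(benzyloxy)-4-methoxy-6-pentylphenoxy]bicyclo[4.2.0]octa-1,3,5-trien-7-one | CCCCCc1cc(OC)cc(OCc2ccccc2)c1Oc1cc(OCc2ccccc2)cc2c1C(=O)C2 | intermediate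
18 | hexanal | CCCCCC=O | starting material
19 | [4-(benzyloxy)-2-[2-(benzyloxy)-4-methoxy-6-pentylphenoxy]-6-methylidenecyclohexa-2,4-dien-1-ylidene]methanone (o-quinoid vinylketene) | CCCCCc1cc(OC)cc(OCc2ccccc2)c1OC1=CC(OCc2ccccc2)=CC(=C)C1=C=O | intermediate
20 | 6-(benzyloxy)-8-[2-(benzyloxy)-4-methoxy-6-pentylphenoxy]-3-pentylisochroman-1-one (racemic at C3) | CCCCCC1Cc2cc(OCc3ccccc3)cc(Oc3c(OCc4ccccc4)cc(OC)cc3CCCCC)c2C(=O)O1 | intermediate
21 | 4-(benzyloxy)-2-[2-(benzyloxy)-4-methoxy-6-pentylphenoxy]-6-(2-hydroxyheptyl)-N,N-dimethylbenzamide (racemic at the carbinol carbon) | CCCCCC(O)Cc1cc(OCc2ccccc2)cc(Oc2c(OCc3ccccc3)cc(OC)cc2CCCCC)c1C(=O)N(C)C | intermediate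
22 | 4-(benzyloxy)-2-[2-(benzyloxy)-4-methoxy-6-pentylphenoxy]-N,N-dimethyl-6-(2-oxoheptyl)benzamide | CCCCCC(=O)Cc1cc(OCc2ccccc2)cc(Oc2c(OCc3ccccc3)cc(OC)cc2CCCCC)c1C(=O)N(C)C | intermediate
23 | 6-(benzyloxy)-8-[2-(benzyloxy)-4-methoxy-6-pentylphenoxy]-3-pentyl-1H-isochromen-1-one | CCCCCc1cc2cc(OCc3ccccc3)cc(Oc3c(OCc4ccccc4)cc(OC)cc3CCCCC)c2c(=O)o1 | intermediate
24 | 6-hydroxy-8-(2-hydroxy-4-methoxy-6-pentylphenoxy)-3-pentyl-1H-isochromen-1-one | CCCCCc1cc2cc(O)cc(Oc3c(O)cc(OC)cc3CCCCC)c2c(=O)o1 | target

## Step count and least certain steps

Total step count: 15. Longest linear sequence: 14 steps (steps 1–4 and 6–15, from olivetol 1); the ring A branch contributes one step (step 5) before the fragments meet in step 6.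

**Step 11 (key step).** The ring opening needs a high temperature and its equilibrium lies on the closed side, while the unactivated, enolisable aldehyde is a weak heterodienophile. Capture may therefore be slower than dimerisation of the vinylketene, its interception by traces of water or carboxylic acid, and self-condensation of the aldehyde, so conversion to the lactone may stay low. Photochemical opening at room temperature would be a change of conditions only.

The fallback leaves the pericyclic step for anionic chemistry and sets out from 17. Lithium dimethylamide (LiNMe2, THF, −78 → 0 °C, then aqueous NH4Cl) adds to the strained ketone, and the resulting alkoxide opens the four-membered ring to give, after protonation, 4-(benzyloxy)-2-[2-(benzyloxy)-4-methoxy-6-pentylphenoxy]-N,N,6-trimethylbenzamide F1. Lateral metalation of F1 with LiN(iPr)2 in THF at −78 °C and addition of the benzylic anion to hexanal 18 gives hydroxy amide 21, where the route is rejoined; step 12 is then not needed.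

**Step 9.** Deprotonation ortho to bromine is assisted only by the halogen and may be slow. The aryne can also be lost by addition of amide ion, by intramolecular capture by the neighbouring benzyloxy oxygen of ring B, or the benzyl ethers may suffer base-induced rearrangement during the long heating.

The fallback generates the same aryne 15 by halogen–metal exchange at low temperature; it sets out from phenol 7 and returns at 16. Commercial 3,5-difluoro-4-nitrophenol is benzylated (BnBr, K2CO3) to 5-(benzyloxy)-1,3-difluoro-2-nitrobenzene F2. One fluoride of F2 is displaced by 7 (K2CO3, DMF, 60 °C) to give 5-(benzyloxy)-1-[2-(benzyloxy)-4-methoxy-6-pentylphenoxy]-3-fluoro-2-nitrobenzene F3, the second fluoride being deactivated by the new ether. Reduction with Fe/NH4Cl gives 4-(benzyloxy)-2-[2-(benzyloxy)-4-methoxy-6-pentylphenoxy]-6-fluoroaniline F4, and Sandmeyer bromination as in step 8 gives 5-(benzyloxy)-2-bromo-1-[2-(benzyloxy)-4-methoxy-6-pentylphenoxy]-3-fluorobenzene F5. Treating F5 with n-BuLi in THF at −78 °C in the presence of excess 14 and warming causes bromine–lithium exchange and loss of LiF to aryne 15, which is trapped as ketal 16.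

**Step 8.** The aryl radical of the Sandmeyer reaction lies close to the benzylic hydrogens of ring B (benzyloxy CH2 and pentyl CH2), so intramolecular hydrogen transfer leading to hydrodediazoniation may compete with bromine transfer. The electron-rich system is also prone to azo coupling if diazotisation is incomplete.

The fallback avoids the nitro and diazonium stages; it sets out from phenol 7 and returns at 13. Commercial 4-bromo-3-iodophenol is benzylated (BnBr, K2CO3, acetone) to 4-(benzyloxy)-1-bromo-2-iodobenzene F6. A copper-catalysed Ullmann ether synthesis (CuI, picolinic acid, K3PO4, DMSO, 90 °C) couples 7 selectively at the C–I bond of F6 to give bromide 13 directly. This is shorter but was not made the main route because the coupling of a di-ortho-substituted phenol with an ortho-substituted aryl iodide is less dependable than the SNAr reaction.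

**Step 12.** The lactone carbonyl is flanked by two ortho substituents and deactivated by the para benzyloxy donor, so aminolysis may stop short of completion or the hydroxy amide may relactonise during work-up.

The fallback opens the ring with the smallest nucleophile and carries an ester; it sets out from 20 and returns at 24. Saponification (KOH, aq. EtOH, 70 °C), evaporation and alkylation of the potassium carboxylate with BnBr in DMF give benzyl 4-(benzyloxy)-2-[2-(benzyloxy)-4-methoxy-6-pentylphenoxy]-6-(2-hydroxyheptyl)benzoate F7. Dess–Martin oxidation gives benzyl 4-(benzyloxy)-2-[2-(benzyloxy)-4-methoxy-6-pentylphenoxy]-6-(2-oxoheptyl)benzoate F8. Hydrogenolysis (H2, Pd/C, EtOAc) removes all three benzyl groups before any C=C bond exists and gives 4-hydroxy-2-(2-hydroxy-4-methoxy-6-pentylphenoxy)-6-(2-oxoheptyl)benzoic acid F9. Brief warming of F9 with catalytic TsOH in toluene cyclodehydrates the keto acid to target 24.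

## Further compounds

F1 | step 11 | 4-(benzyloxy)-2-[2-(benzyloxy)-4-methoxy-6-pentylphenoxy]-N,N,6-trimethylbenzamide | CCCCCc1cc(OC)cc(OCc2ccccc2)c1Oc1cc(OCc2ccccc2)cc(C)c1C(=O)N(C)C
F2 | step 9 | 5-(benzyloxy)-1,3-difluoro-2-nitrobenzene | [O-][N+](=O)c1c(F)cc(OCc2ccccc2)cc1F
F3 | step 9 | 5-(benzyloxy)-1-[2-(benzyloxy)-4-methoxy-6-pentylphenoxy]-3-fluoro-2-nitrobenzene | CCCCCc1cc(OC)cc(OCc2ccccc2)c1Oc1cc(OCc2ccccc2)cc(F)c1[N+](=O)[O-]
F4 | step 9 | 4-(benzyloxy)-2-[2-(benzyloxy)-4-methoxy-6-pentylphenoxy]-6-fluoroaniline | CCCCCc1cc(OC)cc(OCc2ccccc2)c1Oc1cc(OCc2ccccc2)cc(F)c1N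
F5 | step 9 | 5-(benzyloxy)-2-bromo-1-[2-(benzyloxy)-4-methoxy-6-pentylphenoxy]-3-fluorobenzene | CCCCCc1cc(OC)cc(OCc2ccccc2)c1Oc1cc(OCc2ccccc2)cc(F)c1Br
F6 | step 8 | 4-(benzyloxy)-1-bromo-2-iodobenzene | Brc1ccc(OCc2ccccc2)cc1I
F7 | step 12 | benzyl 4-(benzyloxy)-2-[2-(benzyloxy)-4-methoxy-6-pentylphenoxy]-6-(2-hydroxyheptyl)benzoate (racemic) | CCCCCC(O)Cc1cc(OCc2ccccc2)cc(Oc2c(OCc3ccccc3)cc(OC)cc2CCCCC)c1C(=O)OCc1ccccc1
F8 | step 12 | benzyl 4-(benzyloxy)-2-[2-(benzyloxy)-4-methoxy-6-pentylphenoxy]-6-(2-oxoheptyl)benzoate | CCCCCC(=O)Cc1cc(OCc2ccccc2)cc(Oc2c(OCc3ccccc3)cc(OC)cc2CCCCC)c1C(=O)OCc1ccccc1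
F9 | step 12 | 4-hydroxy-2-(2-hydroxy-4-methoxy-6-pentylphenoxy)-6-(2-oxoheptyl)benzoic acid | CCCCCC(=O)Cc1cc(O)cc(Oc2c(O)cc(OC)cc2CCCCC)c1C(=O)O
A1 | alternative 1 | 8-[2-(benzyloxy)-4-methoxy-6-pentylphenoxy]-3-pentyl-6-(4,4,5,5-tetramethyl-1,3,2-dioxaborolan-2-yl)-1H-isochromen-1-one | CCCCCc1cc2cc(B3OC(C)(C)C(C)(C)O3)cc(Oc3c(OCc4ccccc4)cc(OC)cc3CCCCC)c2c(=O)o1
A2 | alternative 1 | (Z)-non-3-en-1-yn-4-yl 3-[2-(benzyloxy)-4-methoxy-6-pentylphenoxy]prop-2-ynoate | C#C/C=C(/CCCCC)OC(=O)C#COc1c(OCc2ccccc2)cc(OC)cc1CCCCC
A3 | alternative 1 | 2-ethynyl-4,4,5,5-tetramethyl-1,3,2-dioxaborolane | C#CB1OC(C)(C)C(C)(C)O1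
A4 | alternative 2 | methyl 2-[2-(benzyloxy)-4-methoxy-6-pentylphenoxy]-4-hydroxy-6-[(2-pentyl-1,3-dioxolan-2-yl)methyl]benzoate | COC(=O)c1c(CC2(CCCCC)OCCO2)cc(O)cc1Oc1c(OCc2ccccc2)cc(OC)cc1CCCCC
A5 | alternative 2 | 1-[2-(benzyloxy)-4-methoxy-6-pentylphenoxy]-3-(tert-butyldimethylsilyloxy)cyclohexa-1,3-diene | CC(C)(C)[Si](C)(C)OC1=CCCC(Oc2c(OCc3ccccc3)cc(OC)cc2CCCCC)=C1
A6 | alternative 2 | methyl 4-(2-pentyl-1,3-dioxolan-2-yl)but-2-ynoate | COC(=O)C#CCC1(CCCCC)OCCO1
A7 | alternative 3 | methyl 1-[5-(benzyloxy)-2-(diethylcarbamoyl)-3-methylphenoxy]-2,4-dioxo-6-pentylcyclohexane-1-carboxylate (racemic, one diastereomer drawn, either serves) | CCCCC[C@@H]1CC(=O)CC(=O)[C@]1(Oc2cc(OCc3ccccc3)cc(C)c2C(=O)N(CC)CC)C(=O)OC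
A8 | alternative 3 | dimethyl 2-[5-(benzyloxy)-2-(diethylcarbamoyl)-3-methylphenoxy]propanedioate | COC(=O)C(Oc1cc(OCc2ccccc2)cc(C)c1C(=O)N(CC)CC)C(=O)OC
A9 | alternative 3 | (E)-non-3-en-2-one | CCCCC/C=C/C(C)=O
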